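**Plan**
1. Cuts: the imide N–C16 bond and C12–C13 (aldol); C11–C12 and C9=C11 (two one-carbon units on a C9 carbonyl); C3–C4 (closure of ring A); C10–C1 and C10–C20 (enolate alkylations). What remains is (R)-carvone.
2. Enabling feature: C4 carries the methyl groups C18/C19 and is bonded to C5 of ring B, so it is the isopropenyl carbon of carvone in disguise, and C3 is a carbinol carbon. A tertiary radical at C4 and a formyl carbon C3 sit 1,6 to each other on the trans-diequatorial C5 and C10 bonds of the carvone ring.
3. Forward: carvone is ring B (C5–C10 plus C17). C10 is alkylated twice (C20, then C1–C3), the chain becomes an α-chloro aldehyde, and hydrogen atom transfer to the isopropenyl group closes ring A at C3–C4.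
4. Then C9=O becomes C9–CH2 (C11) by methylenation and hydroboration, C7=C8 becomes the 7β-hydroxy-8(17)-ene through a β-epoxide, C12 enters as a formyl group, and a syn-aldol with a cyano acyl oxazolidinone plus nitrile hydration closes the succinimide.
5. Stereochemistry: C5 from (R)-carvone; C10 by alkylation anti to isopropenyl; C2 by catalyst-controlled chlorination; C3 in the chair transition state of ring closure; C9 by hydroboration anti to the axial C20 methyl; C7 from the β-epoxide; C12/C13 from the (R)-benzyl oxazolidinone.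

Key step: step 5

Remark on locants: names use the labdane numbering of the target (ring A = C1–C5, C10; ring B = C5–C10; C11, C12 chain; C13–C16 imide; C17 on C8; C18/C19 on C4; C20 on C10). α is below and β above the ring plane; 5α-H and 10β-CH3 (trans fusion) hold from compound 8 on.

Assumption: in step 4 the (2S,5S)-antipode of 2,5-diphenylpyrrolidine is taken as the one that delivers the (2R)-chloride; if the sense of induction is the reverse, the (2R,5R)-antipode is used in the same way.

**Step 1**
Reactants: 1 (R)-(−)-carvone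
Product: 3 6-methylcarvone (both C6 epimers), via lithium dienolate of carvone 2 (not isolated)
Conditions: LiN(i-Pr)2 (LDA), THF, −78 °C; MeI, −78 → 0 °C
Reagents that add atoms: iodomethane, CI
Why: kinetic deprotonation at the α′-methylene (future C10) gives the cross-conjugated lithium dienolate, and its enolate alkylation installs the future C20 methyl; the new centre need not be controlled because it is enolized again in step 2.

**Step 2**
Reactants: 3 6-methylcarvone
Product: 5 6-methyl-6-propargylcarvone (methyl cis and propargyl trans to isopropenyl), via lithium enolate of 6-methylcarvone 4 (not isolated)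
Conditions: LiN(i-Pr)2 (LDA), THF, −78 °C; propargyl bromide, DMPU, −78 → 0 °C
Reagents that add atoms: propargyl bromide, C#CCBr
Why: enolate alkylation in which the electrophile should enter the tetrasubstituted enolate anti to the neighbouring isopropenyl group, so the C1–C3 chain ends trans and the methyl cis to it, which sets the quaternary C10.

**Step 3**
Reactants: 5 6-methyl-6-propargylcarvone
Product: 6 keto aldehyde (C10–CH2CH2CHO)
Conditions: CpRu(MeCN)3PF6 (cat.), 5,5′-bis(trifluoromethyl)-2,2′-bipyridine (cat.), NMP/H2O, 25 °C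
Reagents that add atoms: water, O
Why: ruthenium-catalysed anti-Markovnikov hydration of the terminal alkyne through a vinylidene should give the aldehyde and leave the enone and the isopropenyl group untouched; no stereocentre is involved.

**Step 4**
Reactants: 6 keto aldehyde
Product: 7 (2R)-α-chloro aldehyde
Conditions: NCS, (2S,5S)-2,5-diphenylpyrrolidine (10 mol%), CH2Cl2, 0 °C → rt; used at once without chromatography
Reagents that add atoms: N-chlorosuccinimide, O=C1CCC(=O)N1Cl
Why: enamine-catalysed α-chlorination of the aldehyde, in which the C2-symmetric amine and not the remote ring centres should decide the face of chlorine transfer and so set C2.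

**Step 5**
Reactants: 7 (2R)-α-chloro aldehyde
Product: 8 2α-chloro-3β-hydroxy trans-decalin enone
Conditions: Fe(acac)3 (30 mol%), PhSiH3 (2.5 equiv), THF/i-PrOH (4:1), 0.01 M, 40 °C
Reagents that add atoms: none
Why: The iron hydride formed from Fe(acac)3 and PhSiH3 transfers a hydrogen atom to the CH2 terminus of the isopropenyl group, the tertiary C4 radical adds to the formyl carbon C3, and the alkoxy radical is reduced by divalent iron and protonated; the closest known reactions are the iron-hydride reductive cyclization of alkene-tethered ketones and the iron-hydride addition of unactivated alkenes to aldehydes. Ring A closes in a 6-exo-trig mode on the carbonyl through a chair transition state built on the trans-diequatorial C5 and C10 bonds of ring B, which gives the trans-decalin. C3 is the only new stereocentre: with the C2–Cl bond equatorial and antiperiplanar to the forming C3–C4 bond (Felkin–Anh-type activation; an axial chlorine would meet the axial C20 methyl) the carbonyl oxygen should take the pseudo-equatorial site, as in chair-like carbonyl cyclizations to cyclohexanols, which gives the 2α-chloro-3β-ol. C4 becomes the quaternary gem-dimethyl carbon because the transferred hydrogen completes its second methyl group. The step needs hydrogen atom transfer to the isopropenyl group only, which the electron-poor trisubstituted enone alkene secures, and ring closure faster than reduction or intermolecular capture of the radical, which the preorganized 1,6-relationship and high dilution secure.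

**Step 6**
Reactants: 8 2α-chloro-3β-hydroxy trans-decalin enone
Product: 9 3-O-TBS ether of 8
Conditions: TBSOTf, 2,6-lutidine, CH2Cl2, 0 °C
Reagents that add atoms: tert-butyldimethylsilyl triflate, CC(C)(C)[Si](C)(C)OS(=O)(=O)C(F)(F)F
Why: silyl ether formation on the hindered equatorial alcohol keeps an alkoxide from forming next to the C2–Cl bond in the basic steps that follow.

**Step 7**
Reactants: 9 3-O-TBS ether of 8
Product: 10 9(11),7-diene
Conditions: Cp2TiMe2, toluene/THF, 65 °C, dark
Reagents that add atoms: dimethyltitanocene, [CH3-].[CH3-].[Ti+4].c1cc[cH-]c1.c1cc[cH-]c1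
Why: Petasis methylenation through Cp2Ti=CH2 is non-basic and should convert the hindered C9 ketone (flanked by quaternary C10 and C8) into the exocyclic alkene C9=C11 without touching the chloride or the silyl ether.

**Step 8**
Reactants: 10 9(11),7-diene
Product: 12 C11 primary alcohol (9α-H, C7=C8), via C11-alkyl-9-BBN adduct 11 (not isolated)
Conditions: 9-BBN, THF, 0 → 50 °C; NaOH, H2O2, 0 °C
Reagents that add atoms: hydrogen peroxide, OO
Why: hydroboration–oxidation in which boron adds to the terminal C11 and hydrogen is delivered to C9 from the α face, away from the axial C20 methyl on the adjacent carbon, so C9 should become 9α-H with an equatorial CH2OH; the trisubstituted C7=C8 is too hindered for the bulky borane.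

**Step 9**
Reactants: 12 C11 primary alcohol
Product: 13 C11 iodide
Conditions: I2, PPh3, imidazole, toluene/MeCN, 50 °C
Reagents that add atoms: iodine, [I][I]
Why: Appel-type iodination of the only free (primary) hydroxyl by SN2 at C11; no stereocentre is touched.

**Step 10**
Reactants: 13 C11 iodide
Product: 15 7β,8β-epoxide, via 7α-bromo-8β-ol 14 (not isolated)
Conditions: NBS, THF/H2O, 0 °C; K2CO3, MeOH, rt
Reagents that add atoms: water, O
Why: halohydrin formation and ring closure: the bromonium ion should form on the open α face and be opened by water at the tertiary C8 from the β face (Markovnikov and trans-diaxial, Fürst–Plattner), and the 8β-alkoxide then displaces the axial 7α-bromide with inversion to give the β-epoxide that a peracid would not give.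

**Step 11**
Reactants: 15 7β,8β-epoxide
Product: 16 7β-hydroxy-8(17)-ene
Conditions: Et2AlTMP (from lithium 2,2,6,6-tetramethylpiperidide and Et2AlCl), toluene, 0 °C → rt
Reagents that add atoms: none
Why: aluminium-amide isomerization of an epoxide to an allylic alcohol by syn β-elimination: the amide on oxygen-bound aluminium removes a C17 methyl proton while the tertiary C8–O bond breaks, the 9α-H is anti to the β-oxygen and cannot compete, and the untouched C7–O bond keeps the 7β configuration.

**Step 12**
Reactants: 16 7β-hydroxy-8(17)-ene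
Product: 17 3,7-bis-TBS ether iodide
Conditions: TBSOTf, 2,6-lutidine, CH2Cl2, −78 → 0 °C
Reagents that add atoms: tert-butyldimethylsilyl triflate, CC(C)(C)[Si](C)(C)OS(=O)(=O)C(F)(F)F
Why: silyl ether formation masks the allylic alcohol for the organolithium and boron enolate steps.

**Step 13**
Reactants: 17 3,7-bis-TBS ether iodide
Product: 19 C12 aldehyde, via C11 alkyllithium 18 (not isolated)
Conditions: t-BuLi (2.1 equiv), Et2O/pentane, −78 °C; DMF, −78 → 0 °C; H2O
Reagents that add atoms: N,N-dimethylformamide, CN(C)C=O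
Why: iodine–lithium exchange of the primary iodide is fast at −78 °C, where the secondary chloride and the silyl ethers are inert, and formylation of the alkyllithium with DMF adds C12 as the aldehyde.

**Step 14**
Reactants: 20 (R)-4-benzyloxazolidin-2-one, 21 3-cyanopropanoic acid
Product: 23 (R)-4-benzyl-3-(3-cyanopropanoyl)oxazolidin-2-one, via pivalic mixed anhydride 22 (not isolated)
Conditions: PivCl, Et3N, THF, −20 °C; 20, LiCl, rt
Reagents that add atoms: none
Why: N-acylation of the oxazolidinone through the mixed pivalic anhydride, which is attacked at the less hindered carbonyl; the auxiliary stereocentre is not touched.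

**Step 15**
Reactants: 19 C12 aldehyde, 23 (R)-4-benzyl-3-(3-cyanopropanoyl)oxazolidin-2-one
Product: 26 syn-aldol adduct, via dibutylboron Z-enolate 24 (not isolated), via boron aldolate 25 (not isolated)
Conditions: 23, Bu2BOTf, i-Pr2NEt, CH2Cl2, 0 °C; 19, −78 → 0 °C; pH 7 buffer, MeOH, H2O2, 0 °C
Reagents that add atoms: none
Why: Evans syn-aldol: the Z-boron enolate reacts through a Zimmerman–Traxler chair on the face left open by the (R)-benzyl group, which should give the (12S,13R) syn adduct whatever the bias of the remote decalin.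

**Step 16**
Reactants: 26 syn-aldol adduct
Product: 28 3,7-bis-TBS ether of the target, via primary amide 27 (not isolated)
Conditions: [PtH{(PMe2O)2H}(PMe2OH)] (5 mol%), EtOH/H2O, 80 °C; DBU, THF, 0 °C → rt
Reagents that add atoms: water, O
Why: neutral platinum-catalysed nitrile hydration gives the primary amide, whose nitrogen attacks the activated exocyclic imide carbonyl C16 (5-exo-trig acyl substitution) and expels the oxazolidinone to form the succinimide; C12 and C13 are not involved in bond changes.

**Step 17**
Reactants: 28 3,7-bis-TBS ether of the target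
Product: 29 3β-hydroxylissoclimide
Conditions: HF·pyridine, pyridine/THF, 0 °C → rt
Reagents that add atoms: none
Why: fluoride-driven cleavage of both silyl ethers under buffered conditions; the rigid trans-diequatorial chlorohydrin cannot close to an epoxide and no stereocentre is touched.

**Compound list**
1 | (R)-(−)-carvone, (5R)-2-methyl-5-(prop-1-en-2-yl)cyclohex-2-en-1-one | CC1=CC[C@H](CC1=O)C(C)=C | starting material
2 | lithium dienolate of carvone (OLi on the former carbonyl carbon, C=C to the α′-carbon) | CC1=CC[C@H](C=C1O[Li])C(C)=C | intermediate (not isolated)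
3 | 6-methylcarvone, (5R)-2,6-dimethyl-5-(prop-1-en-2-yl)cyclohex-2-en-1-one, both C6 epimers | CC1=CC[C@H](C(C)C1=O)C(C)=C | intermediate
4 | lithium enolate of 6-methylcarvone | CC1=CC[C@H](C(C)=C1O[Li])C(C)=C | intermediate (not isolated)
5 | (5S,6S)-2,6-dimethyl-5-(prop-1-en-2-yl)-6-(prop-2-yn-1-yl)cyclohex-2-en-1-one | CC1=CC[C@@H](C(C)=C)[C@](C)(CC#C)C1=O | intermediate
6 | 3-[(1S,6S)-1,3-dimethyl-2-oxo-6-(prop-1-en-2-yl)cyclohex-3-en-1-yl]propanal | CC1=CC[C@@H](C(C)=C)[C@](C)(CCC=O)C1=O | intermediate
7 | (2R)-2-chloro-3-[(1S,6S)-1,3-dimethyl-2-oxo-6-(prop-1-en-2-yl)cyclohex-3-en-1-yl]propanal | CC1=CC[C@@H](C(C)=C)[C@](C)(C[C@@H](Cl)C=O)C1=O | intermediate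
8 | trans-decalin enone: 2α-chloro, 3β-hydroxy, 4,4-dimethyl, 5α-H, 10β-methyl, C7=C8 with methyl C17 on C8, C9 ketone | CC1=CC[C@H]2C(C)(C)[C@@H](O)[C@H](Cl)C[C@]2(C)C1=O | intermediate
9 | 3β-O-tert-butyldimethylsilyl ether of 8 | CC1=CC[C@H]2C(C)(C)[C@@H](O[Si](C)(C)C(C)(C)C)[C@H](Cl)C[C@]2(C)C1=O | intermediate
10 | diene: 9 with C9=O replaced by C9=C11H2 | CC1=CC[C@H]2C(C)(C)[C@@H](O[Si](C)(C)C(C)(C)C)[C@H](Cl)C[C@]2(C)C1=C | intermediate
11 | C11-alkyl-9-borabicyclo[3.3.1]nonane (boron on C11, 9α-H) | CC1=CC[C@H]2C(C)(C)[C@@H](O[Si](C)(C)C(C)(C)C)[C@H](Cl)C[C@]2(C)[C@H]1CB1C2CCCC1CCC2 | intermediate (not isolated)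
12 | primary alcohol: C9β–CH2OH (C11), 9α-H, C7=C8, 2α-Cl, 3β-OTBS | CC1=CC[C@H]2C(C)(C)[C@@H](O[Si](C)(C)C(C)(C)C)[C@H](Cl)C[C@]2(C)[C@H]1CO | intermediate
13 | primary iodide: 12 with C11–OH replaced by C11–I | CC1=CC[C@H]2C(C)(C)[C@@H](O[Si](C)(C)C(C)(C)C)[C@H](Cl)C[C@]2(C)[C@H]1CI | intermediate
14 | bromohydrin: 7α-bromo, 8β-hydroxy, 8α-methyl | C[C@]1(O)[C@H](Br)C[C@H]2C(C)(C)[C@@H](O[Si](C)(C)C(C)(C)C)[C@H](Cl)C[C@]2(C)[C@H]1CI | intermediate (not isolated)
15 | 7β,8β-epoxide (8α-methyl) | C[C@]12O[C@H]1C[C@H]3C(C)(C)[C@@H](O[Si](C)(C)C(C)(C)C)[C@H](Cl)C[C@]3(C)[C@H]2CI | intermediate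
16 | allylic alcohol: 7β-hydroxy, C8=C17H2, C11 iodide, 2α-Cl, 3β-OTBS | C=C1[C@@H](O)C[C@H]2C(C)(C)[C@@H](O[Si](C)(C)C(C)(C)C)[C@H](Cl)C[C@]2(C)[C@H]1CI | intermediate
17 | 3β,7β-bis(tert-butyldimethylsilyloxy) iodide | C=C1[C@@H](O[Si](C)(C)C(C)(C)C)C[C@H]2C(C)(C)[C@@H](O[Si](C)(C)C(C)(C)C)[C@H](Cl)C[C@]2(C)[C@H]1CI | intermediate
18 | C11 alkyllithium from 17 | C=C1[C@@H](O[Si](C)(C)C(C)(C)C)C[C@H]2C(C)(C)[C@@H](O[Si](C)(C)C(C)(C)C)[C@H](Cl)C[C@]2(C)[C@H]1C[Li] | intermediate (not isolated)
19 | aldehyde: C9β–CH2–CHO (C11, C12), bis-TBS ether | C=C1[C@@H](O[Si](C)(C)C(C)(C)C)C[C@H]2C(C)(C)[C@@H](O[Si](C)(C)C(C)(C)C)[C@H](Cl)C[C@]2(C)[C@H]1CC=O | intermediate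
20 | (R)-4-benzyloxazolidin-2-one | O=C1N[C@H](Cc2ccccc2)CO1 | starting material
21 | 3-cyanopropanoic acid | N#CCCC(=O)O | starting material
22 | 3-cyanopropanoic pivalic anhydride | N#CCCC(=O)OC(=O)C(C)(C)C | intermediate (not isolated)
23 | (R)-4-benzyl-3-(3-cyanopropanoyl)oxazolidin-2-one | N#CCCC(=O)N1[C@H](Cc2ccccc2)COC1=O | intermediate
24 | dibutylboron Z-enolate of 23 | CCCCB(CCCC)O/C(=C\CC#N)N1[C@H](Cc2ccccc2)COC1=O | intermediate (not isolated)
25 | O-dibutylboryl aldolate of 26 | C=C1[C@@H](O[Si](C)(C)C(C)(C)C)C[C@H]2C(C)(C)[C@@H](O[Si](C)(C)C(C)(C)C)[C@H](Cl)C[C@]2(C)[C@H]1C[C@H](OB(CCCC)CCCC)[C@@H](CC#N)C(=O)N1[C@H](Cc2ccccc2)COC1=O | intermediate (not isolated)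
26 | syn-aldol adduct: (12S)-hydroxy, (13R)-cyanomethyl, C16 acyl oxazolidinone | C=C1[C@@H](O[Si](C)(C)C(C)(C)C)C[C@H]2C(C)(C)[C@@H](O[Si](C)(C)C(C)(C)C)[C@H](Cl)C[C@]2(C)[C@H]1C[C@H](O)[C@@H](CC#N)C(=O)N1[C@H](Cc2ccccc2)COC1=O | intermediate
27 | primary amide from 26 (CH2CONH2 on C13) | C=C1[C@@H](O[Si](C)(C)C(C)(C)C)C[C@H]2C(C)(C)[C@@H](O[Si](C)(C)C(C)(C)C)[C@H](Cl)C[C@]2(C)[C@H]1C[C@H](O)[C@@H](CC(N)=O)C(=O)N1[C@H](Cc2ccccc2)COC1=O | intermediate (not isolated)
28 | 3,7-bis-O-tert-butyldimethylsilyl 3β-hydroxylissoclimide | C=C1[C@@H](O[Si](C)(C)C(C)(C)C)C[C@H]2C(C)(C)[C@@H](O[Si](C)(C)C(C)(C)C)[C@H](Cl)C[C@]2(C)[C@H]1C[C@H](O)[C@H]1CC(=O)NC1=O | intermediate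
29 | 3β-hydroxylissoclimide | C=C1[C@@H](O)C[C@H]2C(C)(C)[C@@H](O)[C@H](Cl)C[C@]2(C)[C@H]1C[C@H](O)[C@H]1CC(=O)NC1=O | target

**Step count**
Total: 17 steps. Longest linear sequence: 16 steps (steps 1–13 and 15–17 from carvone); step 14 is the one-step side branch.

**Steps most likely to fail**

Step 5. The ring closure may fail through poor facial selectivity at the formyl carbon, through loss of the C2 configuration by enolization of the chloro aldehyde before closure, or through reduction of the tertiary radical before it reaches the carbonyl. The fallback sets out from aldehyde 6 and brings chlorine in after ring closure. The same iron hydride cyclization on 6 should give the chlorine-free 3-hydroxy enone F1 as C3 epimers. Oxidation with Dess–Martin periodinane gives the 3,9-dione F2. Kinetic enolization at C2, the only α-CH2 of the C3 ketone, with LiN(SiMe3)2 and chlorination with NCS, followed if needed by equilibration to the equatorial chloride, gives the 2α-chloro-3-ketone F3. NaBH4 at low temperature should then deliver hydride axially from the α face and spare the hindered enone, which returns the route to compound 8.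

Step 10. The epoxide may be lost through poor facial selectivity of bromonium formation or through opening at C7 instead of C8. The fallback sets out from iodide 13 and reaches the 7β-alcohol by inversion instead. Epoxidation with m-CPBA from the open α face gives the 7α,8α-epoxide F4. Et2AlTMP isomerizes it to the 7α-hydroxy-8(17)-ene F5, and Dess–Martin periodinane gives the 7-keto-8(17)-ene F6. Reduction with NaBH4/CeCl3·7H2O, by axial hydride delivery, should give the equatorial 7β-alcohol, which is compound 16.

Step 16. The imide may not close because the primary amide is a weak nucleophile, or the free C12 hydroxyl may open the way to retro-aldol cleavage and C13 epimerization under base. The fallback sets out from aldol adduct 26 and closes the ring on a protected substrate with a strong base. Silylation with TBSOTf and 2,6-lutidine gives the C12 silyl ether F7. The same platinum-catalysed hydration gives the primary amide F8. NaN(SiMe3)2 in THF at low temperature deprotonates the amide, which closes onto the acyl oxazolidinone to give the tris-silyl succinimide F9. HF·pyridine then removes all three silyl groups and the route arrives at target 29.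

**Further compounds**
F1 | step 5 | 3-hydroxy-4,4-dimethyl trans-decalin enone without chlorine (C3 epimers) | CC1=CC[C@H]2C(C)(C)C(O)CC[C@]2(C)C1=O
F2 | step 5 | 3,9-dione (C7=C8 enone kept) | CC1=CC[C@H]2C(C)(C)C(=O)CC[C@]2(C)C1=O
F3 | step 5 | 2α-chloro-3-ketone | CC1=CC[C@H]2C(C)(C)C(=O)[C@H](Cl)C[C@]2(C)C1=O
F4 | step 10 | 7α,8α-epoxide (8β-methyl) of 13 | C[C@@]12O[C@@H]1C[C@H]3C(C)(C)[C@@H](O[Si](C)(C)C(C)(C)C)[C@H](Cl)C[C@]3(C)[C@H]2CI
F5 | step 10 | 7α-hydroxy-8(17)-ene | C=C1[C@H](O)C[C@H]2C(C)(C)[C@@H](O[Si](C)(C)C(C)(C)C)[C@H](Cl)C[C@]2(C)[C@H]1CI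
F6 | step 10 | 7-keto-8(17)-ene | C=C1C(=O)C[C@H]2C(C)(C)[C@@H](O[Si](C)(C)C(C)(C)C)[C@H](Cl)C[C@]2(C)[C@H]1CI
F7 | step 16 | 12-O-TBS ether of aldol adduct 26 | C=C1[C@@H](O[Si](C)(C)C(C)(C)C)C[C@H]2C(C)(C)[C@@H](O[Si](C)(C)C(C)(C)C)[C@H](Cl)C[C@]2(C)[C@H]1C[C@H](O[Si](C)(C)C(C)(C)C)[C@@H](CC#N)C(=O)N1[C@H](Cc2ccccc2)COC1=O
F8 | step 16 | primary amide of F7 | C=C1[C@@H](O[Si](C)(C)C(C)(C)C)C[C@H]2C(C)(C)[C@@H](O[Si](C)(C)C(C)(C)C)[C@H](Cl)C[C@]2(C)[C@H]1C[C@H](O[Si](C)(C)C(C)(C)C)[C@@H](CC(N)=O)C(=O)N1[C@H](Cc2ccccc2)COC1=O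
F9 | step 16 | 3,7,12-tris-O-TBS 3β-hydroxylissoclimide | C=C1[C@@H](O[Si](C)(C)C(C)(C)C)C[C@H]2C(C)(C)[C@@H](O[Si](C)(C)C(C)(C)C)[C@H](Cl)C[C@]2(C)[C@H]1C[C@H](O[Si](C)(C)C(C)(C)C)[C@H]1CC(=O)NC1=O
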